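## Retrosynthetic overview

1. The target comes from its deca-MOM ether by one acetal solvolysis at the very end.
2. Each trans-2,3-diaryl-2,3-dihydrobenzofuran comes from an intact benzofuran. C2-lithiation and borate formation with 4-(MOM-oxy)phenyl-Bpin are followed by an arylpalladium-triggered dearomative 1,2-aryl shift from boron to C2. This shift forms the C3–aryl bond in the same event, and protodeboronation then places H on C2.
3. The aryl bromide electrophile is itself 4-bromo-6-(MOM-oxy)benzofuran, so every coupling delivers the next benzofuran. The rings are dearomatised in the order A, B, C, and 1-bromo-3,5-bis(MOM-oxy)benzene caps the chain as ring D.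
4. The first benzofuran (ring A with the E-styryl catechol arm) comes from the same bromobenzofuran, ethene and 4-bromocatechol bis-MOM ether by a double Heck reaction.
5. The bromobenzofuran and the ring D bromide both come from 5-bromoresorcinol, which comes from bromobenzene by double C–H borylation and oxidation. The furan ring is closed first of all, by acetal cyclodehydration.

## Assumptions

- **Stereochemical reading of the target.** Unit A is the dihydrobenzofuran bearing the styryl arm and is (2R,3R). Unit B is (2S,3S). Unit C bears the 3,5-dihydroxyphenyl ring D and is (2R,3R). All three units are trans and the alkene is E.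
- **Ligand sense.** The sense of induction of the ferrocenyl bisphosphine on this new substrate class is not known. One enantiomer of the ligand (the MandyPhos diastereomer) is chosen for the 3R series and its mirror image for the 3S series. A model run is to establish which is which.
- **Abbreviations.** In the ligand formula Ar = 4-MeO-3,5-Me2C6H2. MOM = CH2OCH3.

## Route

**Step 1**
Reactants: 1 bromobenzene
Product: 3 5-bromobenzene-1,3-diol, via 3,5-diborylbromobenzene 2 (not isolated)
Conditions: B2pin2 (1.3 equiv), [Ir(OMe)(cod)]2 (1.5 mol %), dtbpy (3 mol %), cyclohexane, 80 °C; then 30% H2O2, aq NaOH, THF, 0 °C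
Reagents that add atoms: bis(pinacolato)diboron CC1(C)OB(OC1(C)C)B1OC(C)(C)C(C)(C)O1 (boron and pinacol, kept only in 2); hydrogen peroxide OO
Why: Sterically governed iridium-catalysed C–H borylation can place two boryl groups only at the two positions meta to bromine (the para-monoborylated fraction cannot react further and is removed by chromatography), and boronate oxidation then gives the 1,3,5-pattern with the C–Br bond intact.

**Step 2**
Reactants: 3 5-bromobenzene-1,3-diol
Product: 4 1-bromo-3,5-bis(methoxymethoxy)benzene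
Conditions: NaH (2.4 equiv), MOMCl (2.4 equiv), DMF, 0 °C to rt
Reagents that add atoms: chloromethyl methyl ether COCCl
Why: Williamson-type O-alkylation of both sodium phenoxides with the very reactive α-chloro ether is fast and leaves the aryl bromide untouched.

**Step 3**
Reactants: 3 5-bromobenzene-1,3-diol; 5 2-bromo-1,1-dimethoxyethane
Product: 6 3-bromo-5-(2,2-dimethoxyethoxy)phenol
Conditions: K2CO3 (1 equiv), 3 (2 equiv), DMF, 110 °C
Reagents that add atoms: none
Why: Williamson ether synthesis run with the symmetric diol in excess makes the mono-ether the main product, and unreacted 3 is recovered by base extraction.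

**Step 4**
Reactants: 6 3-bromo-5-(2,2-dimethoxyethoxy)phenol
Product: 7 4-bromo-1-benzofuran-6-ol
Conditions: p-toluenesulfonic acid monohydrate (20 mol %), toluene (0.02 M), 110 °C, MeOH distilled off
Reagents that add atoms: none
Why: In this acid-catalysed cyclodehydration of an aryloxyacetaldehyde acetal (intramolecular Friedel–Crafts attack, then loss of methanol) the oxocarbenium ion closes mainly on the ring carbon para to the free hydroxyl, which is the carbon next to bromine.

**Step 5**
Reactants: 7 4-bromo-1-benzofuran-6-ol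
Product: 8 4-bromo-6-(methoxymethoxy)-1-benzofuran
Conditions: NaH, MOMCl, DMF, 0 °C to rt
Reagents that add atoms: chloromethyl methyl ether COCCl
Why: Williamson-type O-alkylation of the phenoxide proceeds under basic conditions that the acid-sensitive benzofuran tolerates.

**Step 6**
Reactants: 9 4-bromophenol
Product: 10 1-bromo-4-(methoxymethoxy)benzene
Conditions: NaH, MOMCl, DMF, 0 °C to rt
Reagents that add atoms: chloromethyl methyl ether COCCl
Why: This is a routine Williamson-type MOM protection of a phenoxide.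

**Step 7**
Reactants: 10 1-bromo-4-(methoxymethoxy)benzene
Product: 11 2-[4-(methoxymethoxy)phenyl]-4,4,5,5-tetramethyl-1,3,2-dioxaborolane
Conditions: B2pin2, PdCl2(dppf) (2 mol %), KOAc, dioxane, 90 °C
Reagents that add atoms: bis(pinacolato)diboron CC1(C)OB(OC1(C)C)B1OC(C)(C)C(C)(C)O1
Why: Miyaura borylation of an unhindered aryl bromide works well, and the weak acetate base prevents follow-up Suzuki coupling while the MOM ether is inert.

**Step 8**
Reactants: 12 benzene-1,2-diol
Product: 13 1,2-bis(methoxymethoxy)benzene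
Conditions: NaH (2.4 equiv), MOMCl (2.4 equiv), DMF, 0 °C to rt
Reagents that add atoms: chloromethyl methyl ether COCCl
Why: Williamson-type double O-alkylation masks the oxidation-prone catechol.

**Step 9**
Reactants: 13 1,2-bis(methoxymethoxy)benzene
Product: 14 4-bromo-1,2-bis(methoxymethoxy)benzene
Conditions: NBS (1.0 equiv), MeCN, 0 °C to rt
Reagents that add atoms: N-bromosuccinimide O=C1CCC(=O)N1Br
Why: Electrophilic aromatic bromination of a 1,2-dialkoxybenzene goes para to one oxygen, and NBS in acetonitrile liberates no strong acid, so the acetals survive.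

**Step 10**
Reactants: 14 4-bromo-1,2-bis(methoxymethoxy)benzene; 15 ethene; 8 4-bromo-6-(methoxymethoxy)-1-benzofuran
Product: 17 4-{(E)-2-[3,4-bis(methoxymethoxy)phenyl]ethenyl}-6-(methoxymethoxy)-1-benzofuran, via styrene 16 (not isolated)
Conditions: 14, ethene (8 bar), Pd(OAc)2 (2 mol %), P(o-tol)3 (6 mol %), Et3N, DMF, 110 °C; vent; then 8 (0.9 equiv), 110 °C
Reagents that add atoms: none
Why: In this one-pot double Mizoroki–Heck reaction excess ethene stops the first stage at the styrene, and in the second stage syn insertion and syn β-hydride elimination give the E-stilbene.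

**Step 11**
Reactants: 17 4-{(E)-2-[3,4-bis(methoxymethoxy)phenyl]ethenyl}-6-(methoxymethoxy)-1-benzofuran; 11 2-[4-(methoxymethoxy)phenyl]-4,4,5,5-tetramethyl-1,3,2-dioxaborolane; 8 4-bromo-6-(methoxymethoxy)-1-benzofuran
Product: 21 (2R,3R)-dihydrobenzofuran unit A bearing benzofuran ring B at C3, via 2-lithiobenzofuran 18 (not isolated), via lithium diarylborate 19 (not isolated), via tertiary boronic ester 20 (not isolated)
Conditions: nBuLi (1.05 equiv), THF, −78 °C; 11 (1.05 equiv), −78 °C to rt; Pd(OAc)2 (3 mol %), Fe[C5H3(PAr2)CH(NMe2)Ph]2 (3.6 mol %, enantiomer chosen for (2R,3R)-20), KOSO2CF3 (2 equiv), 8 (1.2 equiv), THF, 60 °C; then Bu4NF·3H2O (3 equiv), 45 °C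
Reagents that add atoms: n-butyllithium [Li]CCCC (lithium, kept only in 18 and 19)
Why: Proposed new method: oxidative addition of 8 to zerovalent palladium and bromide abstraction by KOSO2CF3 give a cationic divalent arylpalladium that binds the C2=C3 bond of the electron-rich borate 19 and triggers a dearomative 1,2-shift of the 4-(methoxymethoxy)phenyl group from boron to C2, anti to the metal, while C3 is palladated; C2 is then quaternary, so no β-hydride elimination is possible and stereoretentive C3–aryl reductive elimination gives 20 with the two aryl groups trans; the chiral bisphosphine selects the benzofuran face and so fixes C3 as R and C2 with it, and the known stereoretentive fluoride-promoted protodeboronation of tertiary benzylic boronic esters leaves C2 as R; the closest known reaction types are the enantioselective palladium-catalysed conjunctive cross-coupling of alkenylboron ate complexes, the allylpalladium-triggered 1,2-boronate shift of indol-2-yl borates and the halonium-triggered shift in benzofuran-2-yl borates.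

**Step 12**
Reactants: 21 (2R,3R)-dihydrobenzofuran unit A bearing benzofuran ring B at C3; 11 2-[4-(methoxymethoxy)phenyl]-4,4,5,5-tetramethyl-1,3,2-dioxaborolane; 8 4-bromo-6-(methoxymethoxy)-1-benzofuran
Product: 25 bis-dihydrobenzofuran (A 2R,3R / B 2S,3S) bearing benzofuran ring C at C3 of unit B, via 2-lithiobenzofuran 22 (not isolated), via lithium diarylborate 23 (not isolated), via tertiary boronic ester 24 (not isolated)
Conditions: nBuLi (1.05 equiv), THF, −78 °C; 11 (1.05 equiv), −78 °C to rt; Pd(OAc)2 (5 mol %), Fe[C5H3(PAr2)CH(NMe2)Ph]2 (6 mol %, enantiomer chosen for 3S in unit B), KOSO2CF3 (2 equiv), 8 (1.3 equiv), THF, 60 °C; then Bu4NF·3H2O (3 equiv), 45 °C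
Reagents that add atoms: n-butyllithium [Li]CCCC (lithium, kept only in 22 and 23)
Why: Proposed new method: this is the same arylpalladium-triggered dearomative 1,2-aryl shift from boron to C2 as in step 11 (closest known type: palladium-catalysed conjunctive cross-coupling of alkenylboron ate complexes), now on ring B; the only kinetically acidic site at −78 °C is the benzofuran C2–H, because the crowded triaryl-substituted C3–H of unit A is deprotonated far more slowly; the mirror-image ligand sets C3 of unit B as S under catalyst control, anti migration gives the trans diaryl array, retentive protodeboronation leaves C2 as S, and any minor diastereomer is removed by chromatography.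

**Step 13**
Reactants: 25 bis-dihydrobenzofuran (A 2R,3R / B 2S,3S) bearing benzofuran ring C at C3 of unit B; 11 2-[4-(methoxymethoxy)phenyl]-4,4,5,5-tetramethyl-1,3,2-dioxaborolane; 4 1-bromo-3,5-bis(methoxymethoxy)benzene
Product: 29 deca-MOM ether of the target (A 2R,3R / B 2S,3S / C 2R,3R), via 2-lithiobenzofuran 26 (not isolated), via lithium diarylborate 27 (not isolated), via tertiary boronic ester 28 (not isolated)
Conditions: nBuLi (1.05 equiv), THF, −78 °C; 11 (1.05 equiv), −78 °C to rt; Pd(OAc)2 (5 mol %), Fe[C5H3(PAr2)CH(NMe2)Ph]2 (6 mol %, enantiomer chosen for 3R in unit C), KOSO2CF3 (2 equiv), 4 (1.3 equiv), THF, 60 °C; then Bu4NF·3H2O (3 equiv), 45 °C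
Reagents that add atoms: n-butyllithium [Li]CCCC (lithium, kept only in 26 and 27)
Why: Proposed new method: this is the third use of the arylpalladium-triggered dearomative 1,2-aryl shift from boron to C2 (closest known type: palladium-catalysed conjunctive cross-coupling of alkenylboron ate complexes), with the unhindered bromide 4 delivering ring D to C3 of ring C; the ligand of step 11 sets C3 as R, anti migration places the C2 aryl group trans, and retentive protodeboronation leaves C2 as R.

**Step 14**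
Reactants: 29 deca-MOM ether of the target
Product: 30 target CNP0099535.1
Conditions: HCl (0.5 M), MeOH/THF 1:1, 40 °C, argon, dark
Reagents that add atoms: none
Why: Acid-catalysed acetal solvolysis (transacetalisation to dimethoxymethane) frees all ten phenols under conditions mild enough for the stilbene, C3 is not acid-labile, and any C2 epimer would equilibrate to the desired trans isomer through reversible benzylic C2–O opening.

## Compound list

1 | bromobenzene | Brc1ccccc1 | starting material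
2 | 2,2'-(5-bromobenzene-1,3-diyl)bis(4,4,5,5-tetramethyl-1,3,2-dioxaborolane) | Brc1cc(B2OC(C)(C)C(C)(C)O2)cc(B2OC(C)(C)C(C)(C)O2)c1 | intermediate
3 | 5-bromobenzene-1,3-diol | Oc1cc(O)cc(Br)c1 | intermediate
4 | 1-bromo-3,5-bis(methoxymethoxy)benzene | COCOc1cc(Br)cc(OCOC)c1 | intermediate
5 | 2-bromo-1,1-dimethoxyethane | COC(CBr)OC | starting material
6 | 3-bromo-5-(2,2-dimethoxyethoxy)phenol | COC(COc1cc(O)cc(Br)c1)OC | intermediate
7 | 4-bromo-1-benzofuran-6-ol | Oc1cc(Br)c2ccoc2c1 | intermediate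
8 | 4-bromo-6-(methoxymethoxy)-1-benzofuran | COCOc1cc(Br)c2ccoc2c1 | intermediate
9 | 4-bromophenol | Oc1ccc(Br)cc1 | starting material
10 | 1-bromo-4-(methoxymethoxy)benzene | COCOc1ccc(Br)cc1 | intermediate
11 | 2-[4-(methoxymethoxy)phenyl]-4,4,5,5-tetramethyl-1,3,2-dioxaborolane | COCOc1ccc(B2OC(C)(C)C(C)(C)O2)cc1 | intermediate
12 | benzene-1,2-diol | Oc1ccccc1O | starting material
13 | 1,2-bis(methoxymethoxy)benzene | COCOc1ccccc1OCOC | intermediate
14 | 4-bromo-1,2-bis(methoxymethoxy)benzene | COCOc1ccc(Br)cc1OCOC | intermediate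
15 | ethene | C=C | starting material
16 | 4-ethenyl-1,2-bis(methoxymethoxy)benzene | C=Cc1ccc(OCOC)c(OCOC)c1 | intermediate
17 | 4-{(E)-2-[3,4-bis(methoxymethoxy)phenyl]ethenyl}-6-(methoxymethoxy)-1-benzofuran | COCOc1cc(/C=C/c2ccc(OCOC)c(OCOC)c2)c2ccoc2c1 | intermediate
18 | {4-[(E)-2-[3,4-bis(methoxymethoxy)phenyl]ethenyl]-6-(methoxymethoxy)-1-benzofuran-2-yl}lithium | [Li]c1cc2c(/C=C/c3ccc(OCOC)c(OCOC)c3)cc(OCOC)cc2o1 | intermediate
19 | lithium (pinacolato)[4-(methoxymethoxy)phenyl]{4-[(E)-2-[3,4-bis(methoxymethoxy)phenyl]ethenyl]-6-(methoxymethoxy)-1-benzofuran-2-yl}borate | [Li+].COCOc1ccc(cc1)[B-]1(OC(C)(C)C(C)(C)O1)c1cc2c(/C=C/c3ccc(OCOC)c(OCOC)c3)cc(OCOC)cc2o1 | intermediate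
20 | (2R,3R)-4-{(E)-2-[3,4-bis(methoxymethoxy)phenyl]ethenyl}-6-(methoxymethoxy)-3-[6-(methoxymethoxy)-1-benzofuran-4-yl]-2-[4-(methoxymethoxy)phenyl]-2-(4,4,5,5-tetramethyl-1,3,2-dioxaborolan-2-yl)-2,3-dihydro-1-benzofuran (aryl groups at C2 and C3 trans, boryl cis to the C3 aryl) | COCOc1ccc([C@]2(B3OC(C)(C)C(C)(C)O3)Oc3cc(OCOC)cc(/C=C/c4ccc(OCOC)c(OCOC)c4)c3[C@H]2c2cc(OCOC)cc3occc23)cc1 | intermediate
21 | (2R,3R)-4-{(E)-2-[3,4-bis(methoxymethoxy)phenyl]ethenyl}-6-(methoxymethoxy)-3-[6-(methoxymethoxy)-1-benzofuran-4-yl]-2-[4-(methoxymethoxy)phenyl]-2,3-dihydro-1-benzofuran | COCOc1ccc([C@@H]2Oc3cc(OCOC)cc(/C=C/c4ccc(OCOC)c(OCOC)c4)c3[C@H]2c2cc(OCOC)cc3occc23)cc1 | intermediate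
22 | 2-lithio derivative of 21 (Li at C2 of benzofuran ring B; unit A 2R,3R) | COCOc1ccc([C@@H]2Oc3cc(OCOC)cc(/C=C/c4ccc(OCOC)c(OCOC)c4)c3[C@H]2c2cc(OCOC)cc3oc([Li])cc23)cc1 | intermediate
23 | lithium (pinacolato)[4-(methoxymethoxy)phenyl]borate carried at C2 of benzofuran ring B of 21 (unit A 2R,3R) | [Li+].COCOc1ccc([C@@H]2Oc3cc(OCOC)cc(/C=C/c4ccc(OCOC)c(OCOC)c4)c3[C@H]2c2cc(OCOC)cc3oc(cc23)[B-]2(OC(C)(C)C(C)(C)O2)c2ccc(OCOC)cc2)cc1 | intermediate
24 | 2-(4,4,5,5-tetramethyl-1,3,2-dioxaborolan-2-yl) analogue of 25 (boryl in place of H at C2 of unit B, cis to the C3 aryl; A 2R,3R, B 2S,3S) | COCOc1ccc([C@@]2(B7OC(C)(C)C(C)(C)O7)Oc3cc(OCOC)cc([C@@H]4c5c(/C=C/c6ccc(OCOC)c(OCOC)c6)cc(OCOC)cc5O[C@H]4c4ccc(OCOC)cc4)c3[C@@H]2c2cc(OCOC)cc3occc23)cc1 | intermediate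
25 | (2S,3S)-4-[(2R,3R)-4-{(E)-2-[3,4-bis(methoxymethoxy)phenyl]ethenyl}-6-(methoxymethoxy)-2-[4-(methoxymethoxy)phenyl]-2,3-dihydro-1-benzofuran-3-yl]-6-(methoxymethoxy)-3-[6-(methoxymethoxy)-1-benzofuran-4-yl]-2-[4-(methoxymethoxy)phenyl]-2,3-dihydro-1-benzofuran | COCOc1ccc([C@H]2Oc3cc(OCOC)cc([C@@H]4c5c(/C=C/c6ccc(OCOC)c(OCOC)c6)cc(OCOC)cc5O[C@H]4c4ccc(OCOC)cc4)c3[C@@H]2c2cc(OCOC)cc3occc23)cc1 | intermediate
26 | 2-lithio derivative of 25 (Li at C2 of benzofuran ring C; A 2R,3R, B 2S,3S) | COCOc1ccc([C@H]2Oc3cc(OCOC)cc([C@@H]4c5c(/C=C/c6ccc(OCOC)c(OCOC)c6)cc(OCOC)cc5O[C@H]4c4ccc(OCOC)cc4)c3[C@@H]2c2cc(OCOC)cc3oc([Li])cc23)cc1 | intermediate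
27 | lithium (pinacolato)[4-(methoxymethoxy)phenyl]borate carried at C2 of benzofuran ring C of 25 (A 2R,3R, B 2S,3S) | [Li+].COCOc1ccc([C@H]2Oc3cc(OCOC)cc([C@@H]4c5c(/C=C/c6ccc(OCOC)c(OCOC)c6)cc(OCOC)cc5O[C@H]4c4ccc(OCOC)cc4)c3[C@@H]2c2cc(OCOC)cc3oc(cc23)[B-]2(OC(C)(C)C(C)(C)O2)c2ccc(OCOC)cc2)cc1 | intermediate
28 | 2-(4,4,5,5-tetramethyl-1,3,2-dioxaborolan-2-yl) analogue of 29 (boryl in place of H at C2 of unit C, cis to ring D; A 2R,3R, B 2S,3S, C 2R,3R) | COCOc1ccc([C@H]2Oc3cc(OCOC)cc([C@@H]4c5c(/C=C/c6ccc(OCOC)c(OCOC)c6)cc(OCOC)cc5O[C@H]4c4ccc(OCOC)cc4)c3[C@@H]2c2cc(OCOC)cc3c2[C@@H](c2cc(OCOC)cc(OCOC)c2)[C@](B2OC(C)(C)C(C)(C)O2)(c2ccc(OCOC)cc2)O3)cc1 | intermediate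
29 | deca-MOM ether of the target: (2R,3R)-3-[3,5-bis(methoxymethoxy)phenyl]-6-(methoxymethoxy)-2-[4-(methoxymethoxy)phenyl]-2,3-dihydro-1-benzofuran whose C4 is bonded to C3 of unit B of 25 (B 2S,3S, A 2R,3R, E-alkene) | COCOc1ccc([C@H]2Oc3cc(OCOC)cc([C@@H]4c5c(/C=C/c6ccc(OCOC)c(OCOC)c6)cc(OCOC)cc5O[C@H]4c4ccc(OCOC)cc4)c3[C@@H]2c2cc(OCOC)cc3c2[C@@H](c2cc(OCOC)cc(OCOC)c2)[C@H](c2ccc(OCOC)cc2)O3)cc1 | intermediate
30 | CNP0099535.1 (A 2R,3R; B 2S,3S; C 2R,3R; E-alkene) | Oc1ccc([C@H]2Oc3cc(O)cc([C@@H]4c5c(/C=C/c6ccc(O)c(O)c6)cc(O)cc5O[C@H]4c4ccc(O)cc4)c3[C@@H]2c2cc(O)cc3c2[C@@H](c2cc(O)cc(O)c2)[C@H](c2ccc(O)cc2)O3)cc1 | target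

## Step count and risks

Total steps: 14.
Longest linear sequence: 9 steps (1, 3, 4, 5, 10, 11, 12, 13, 14).

**Step 11 (the new coupling, which recurs in steps 12 and 13).**
- *Risk.* The benzofuranyl or aryl group of borate 19 may transfer directly to palladium, giving Suzuki–Miyaura biaryls instead of the 1,2-shift. The enantioselectivity is also unknown.
- *Fallback.* It uses known chemistry, sets out from 3, 8, 10 and 16, and returns at 21. Compound 16 is isolated by stopping step 10 after the ethene stage.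
- *Ring A aldehyde.* Vilsmeier–Haack formylation of 3 (POCl3, DMF) gives 2-bromo-4,6-dihydroxybenzaldehyde F1. Its non-chelated para-hydroxyl is protected selectively (MOMCl, K2CO3, acetone) to give 2-bromo-6-hydroxy-4-(methoxymethoxy)benzaldehyde F2. The chelated hydroxyl is then acylated (Boc2O, iPr2NEt, DMAP) to give tert-butyl 3-bromo-2-formyl-5-(methoxymethoxy)phenyl carbonate F3.
- *Sulfonium salt.* In parallel, 10 is converted (nBuLi, THF, −78 °C) into [4-(methoxymethoxy)phenyl]lithium F4. This is trapped with paraformaldehyde as [4-(methoxymethoxy)phenyl]methanol F5. Tetrahydrothiophene and HBF4·OEt2 turn F5 into 1-[4-(methoxymethoxy)benzyl]thiolan-1-ium tetrafluoroborate F6.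
- *Annulation.* Bromine–lithium exchange on 8 (nBuLi, −78 °C) gives [6-(methoxymethoxy)-1-benzofuran-4-yl]lithium F7. F7 adds to the aldehyde of F3. Boc migration and loss of tert-butyl carbonate on warming with MgBr2·OEt2 release the o-quinone methide 5-bromo-3-(methoxymethoxy)-6-{[6-(methoxymethoxy)-1-benzofuran-4-yl]methylidene}cyclohexa-2,4-dien-1-one F8. This is intercepted by the sulfonium benzylide 1-{[4-(methoxymethoxy)phenyl]methanidyl}thiolan-1-ium F9 (from F6 and LiN(SiMe3)2). The reaction is the known trans-selective [4+1] annulation of o-quinone methides with sulfur ylides.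
- *Resolution and return.* The racemic trans product is resolved by preparative chiral-phase SFC to (2R,3R)-4-bromo-6-(methoxymethoxy)-3-[6-(methoxymethoxy)-1-benzofuran-4-yl]-2-[4-(methoxymethoxy)phenyl]-2,3-dihydro-1-benzofuran F10. A Mizoroki–Heck reaction of F10 with 16 (Pd(OAc)2, P(o-tol)3, Et3N, DMF, 100 °C) gives 21.

**Step 4.**
- *Risk.* Cyclisation may occur between the two oxygens, giving the 6-bromo-4-hydroxy isomer. The electron-rich benzofuranol may also oligomerise under acid.
- *Fallback.* It sets out from 3 and returns at 7. The furan carbons are brought in by acylation instead of an acetal.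
- *Sequence.* Friedel–Crafts acylation of 3 with chloroacetyl chloride and AlCl3 (nitrobenzene, 60 °C) occurs para to one hydroxyl and gives 1-(2-bromo-4,6-dihydroxyphenyl)-2-chloroethan-1-one F11. NaOAc in refluxing MeOH closes it to 4-bromo-6-hydroxy-1-benzofuran-3(2H)-one F12. NaBH4 (MeOH, 0 °C) gives 4-bromo-2,3-dihydro-1-benzofuran-3,6-diol F13. Dilute HCl in the work-up dehydrates F13 to 7.

**Step 14.**
- *Risk.* The free polyphenol sits for a long time in protic acid. Benzylic C2–O opening followed by cationic cyclisation onto the stilbene or a neighbouring resorcinol ring could occur, and a deca-phenol is hard to purify.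
- *Fallback.* It sets out from 29 and returns at 30.
- *Sequence.* The MOM groups are transferred to a soft nucleophile in minutes under aprotic conditions (ZnBr2, n-PrSH, CH2Cl2, 0 °C). The crude 30 is peracetylated at once (Ac2O, pyridine) to the decaacetate of the target F14, which is stable on silica and is purified there. The phenols are finally released without acid (K2CO3, MeOH, 0 °C, argon) to give 30.

## Further compounds

F1 | step 11 | 2-bromo-4,6-dihydroxybenzaldehyde | O=Cc1c(O)cc(O)cc1Br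
F2 | step 11 | 2-bromo-6-hydroxy-4-(methoxymethoxy)benzaldehyde | O=Cc1c(O)cc(OCOC)cc1Br
F3 | step 11 | tert-butyl 3-bromo-2-formyl-5-(methoxymethoxy)phenyl carbonate | CC(C)(C)OC(=O)Oc1cc(OCOC)cc(Br)c1C=O
F4 | step 11 | [4-(methoxymethoxy)phenyl]lithium | [Li]c1ccc(OCOC)cc1
F5 | step 11 | [4-(methoxymethoxy)phenyl]methanol | COCOc1ccc(CO)cc1
F6 | step 11 | 1-[4-(methoxymethoxy)benzyl]thiolan-1-ium tetrafluoroborate | COCOc1ccc(C[S+]2CCCC2)cc1.F[B-](F)(F)F
F7 | step 11 | [6-(methoxymethoxy)-1-benzofuran-4-yl]lithium | [Li]c1cc(OCOC)cc2occc12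
F8 | step 11 | 5-bromo-3-(methoxymethoxy)-6-{[6-(methoxymethoxy)-1-benzofuran-4-yl]methylidene}cyclohexa-2,4-dien-1-one | O=C1C=C(OCOC)C=C(Br)C1=Cc1cc(OCOC)cc2occc12
F9 | step 11 | 1-{[4-(methoxymethoxy)phenyl]methanidyl}thiolan-1-ium | COCOc1ccc([CH-][S+]2CCCC2)cc1
F10 | step 11 | (2R,3R)-4-bromo-6-(methoxymethoxy)-3-[6-(methoxymethoxy)-1-benzofuran-4-yl]-2-[4-(methoxymethoxy)phenyl]-2,3-dihydro-1-benzofuran | COCOc1ccc([C@@H]2Oc3cc(OCOC)cc(Br)c3[C@H]2c2cc(OCOC)cc3occc23)cc1
F11 | step 4 | 1-(2-bromo-4,6-dihydroxyphenyl)-2-chloroethan-1-one | O=C(CCl)c1c(O)cc(O)cc1Br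
F12 | step 4 | 4-bromo-6-hydroxy-1-benzofuran-3(2H)-one | O=C1COc2cc(O)cc(Br)c21
F13 | step 4 | 4-bromo-2,3-dihydro-1-benzofuran-3,6-diol (racemic) | OC1COc2cc(O)cc(Br)c21
F14 | step 14 | decaacetate of the target (A 2R,3R; B 2S,3S; C 2R,3R; E-alkene) | CC(=O)Oc1ccc([C@H]2Oc3cc(OC(C)=O)cc([C@@H]4c5c(/C=C/c6ccc(OC(C)=O)c(OC(C)=O)c6)cc(OC(C)=O)cc5O[C@H]4c4ccc(OC(C)=O)cc4)c3[C@@H]2c2cc(OC(C)=O)cc3c2[C@@H](c2cc(OC(C)=O)cc(OC(C)=O)c2)[C@H](c2ccc(OC(C)=O)cc2)O3)cc1
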